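**Assumption:** the SMILES is taken literally and read with germacrane numbering (12,6-lactone, ester on C8, OH on C3, 4Z olefin, cis 1,10-epoxide); configuration 1R,3S,6R,7R,8R,10S and 2′R,3′R in the ester.

## Retrosynthetic overview

1. Last ring: the ten-membered carbocycle, closed by ring-closing metathesis at C4=C5 (4Z); only removal of the C3 silyl ether follows.
2. Before ring closure: C8 ester by Mitsunobu inversion with (2R,3R)-epoxyangelic acid; C1–C10 cis-epoxide by reagent-controlled epoxidation of a Z-trisubstituted olefin.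
3. C7–C8 bond and the α-methylene lactone: zinc Barbier coupling of a C8 aldehyde with (5R)-3-(bromomethyl)-5-vinylbutenolide (first ring, from carboxylative lactonisation of a Z-iodoallylic alcohol).
4. Key step: the C8–C9–C10(CH3)=C1–C2–C3 segment is cut out of 3-methylanisole by Birch dearomatisation and ozonolytic ring scission (C–OMe carbon becomes the C8 ester, its CH neighbour the C3 aldehyde); the arene ring dictates the Z olefin that later becomes the cis-epoxide.
5. Ring order: butenolide, fragment union, then the ten-membered ring; both oxiranes are in place before macrocyclisation.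

## Route

Step 1
Reactants: 1 3-methylanisole
Product: 2 1-methoxy-5-methylcyclohexa-1,4-diene
Conditions: Li, liquid NH3, THF, t-BuOH, −78 to −33 °C
Reagents that add atoms: none
Why: Birch reduction (key dearomatisation) protonates the radical anion ortho and meta to OMe so that the OMe- and CH3-bearing carbons stay sp2, which stores the future C1=C10 olefin with its two CH2 neighbours cis inside a six-membered ring (no stereocentre formed).

Step 2
Reactants: 2 1-methoxy-5-methylcyclohexa-1,4-diene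
Product: 4 methyl (3Z)-3-methyl-6-oxohex-3-enoate, via methoxy hydroperoxide 3 (not isolated)
Conditions: O3 (1.0 equiv), CH2Cl2–MeOH 4:1, pyridine (0.1 equiv), −78 °C; then Me2S, −78 °C to rt
Reagents that add atoms: ozone, O=[O+][O-]
Why: Chemoselective Criegee ozonolysis of the far more electron-rich enol ether opens the ring so that the OMe carbon becomes the C8 methyl ester and its CH partner the C3 aldehyde (methanol traps the carbonyl oxide as 3 and Me2S reduces it), while the untouched olefin keeps the ring-derived Z geometry.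

Step 3
Reactants: 4 methyl (3Z)-3-methyl-6-oxohex-3-enoate; 5 2-iodopropene
Product: 6 methyl (3Z,6S)-3,7-dimethyl-6-(triethylsilyloxy)octa-3,7-dienoate
Conditions: CrCl2 (10 mol%), NiCl2·2,9-dimethyl-1,10-phenanthroline (2 mol%), Kishi-type chiral sulfonamide–oxazoline ligand (11 mol%, antipode giving the 6S carbinol), Et3N (20 mol%), Mn powder, LiCl, Et3SiCl, MeCN, rt
Reagents that add atoms: chlorotriethylsilane, CC[Si](Cl)(CC)CC
Why: Catalytic asymmetric Nozaki–Hiyama–Kishi alkenylation adds the 2-propenyl group only to the aldehyde (ester inert, no base so the β,γ-unsaturated aldehyde does not conjugate), the chiral ligand on chromium selecting the aldehyde face that gives the 6S carbinol (C3 of the target), which Et3SiCl silylates as it releases the chromium.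

Step 4
Reactants: 6 methyl (3Z,6S)-3,7-dimethyl-6-(triethylsilyloxy)octa-3,7-dienoate
Product: 7 (3Z,6S)-3,7-dimethyl-6-(triethylsilyloxy)octa-3,7-dienal
Conditions: i-Bu2AlH (1.1 equiv), CH2Cl2, −78 °C; aq potassium sodium tartrate
Reagents that add atoms: none
Why: Partial ester reduction with one equivalent of i-Bu2AlH at −78 °C stops at the tetrahedral aluminium hemiacetal, which gives the C8 aldehyde on work-up without touching the olefins or the silyl ether (no stereocentre formed).

Step 5
Reactants: 8 acrolein; 9 tert-butyldimethyl(prop-2-yn-1-yloxy)silane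
Product: 11 (3R)-6-[(tert-butyldimethylsilyl)oxy]hex-1-en-4-yn-3-ol, via alkynylzinc 10 (not isolated)
Conditions: 9, Me2Zn (2.5 equiv), ProPhenol ligand (10 mol%, antipode giving the 3R carbinol), Ph3P=O (20 mol%), toluene, 0 °C; then 8, 0 °C
Reagents that add atoms: none
Why: Trost zinc–ProPhenol catalysed alkynylation delivers the alkynylzinc 10 in a 1,2-fashion to one enantiotopic face of acrolein, which sets the future C6 carbinol as 3R.

Step 6
Reactants: 11 (3R)-6-[(tert-butyldimethylsilyl)oxy]hex-1-en-4-yn-3-ol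
Product: 13 (3R,4Z)-6-[(tert-butyldimethylsilyl)oxy]-5-iodohexa-1,4-dien-3-ol, via cyclic vinylalanate 12 (not isolated)
Conditions: NaAlH2(OCH2CH2OCH3)2 (1.1 equiv), THF, 0 °C to rt; then I2, −78 °C
Reagents that add atoms: iodine, [I][I]
Why: Alkoxide-directed trans-hydroalumination puts hydride on the proximal and aluminium on the distal alkyne carbon through the five-membered alanate 12, and iodinolysis with retention gives the Z-iodoalkene with the stereocentre untouched.

Step 7
Reactants: 13 (3R,4Z)-6-[(tert-butyldimethylsilyl)oxy]-5-iodohexa-1,4-dien-3-ol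
Product: 16 (5R)-3-{[(tert-butyldimethylsilyl)oxy]methyl}-5-vinylfuran-2(5H)-one, via dilithio alkoxide 14 (not isolated), via hydroxy acid 15 (not isolated)
Conditions: t-BuLi (3.1 equiv), Et2O, −78 °C; CO2 gas, −78 to 0 °C; then 0.5 M HCl, 0 °C
Reagents that add atoms: carbon dioxide, O=C=O
Why: Iodine–lithium exchange with retention of olefin geometry, carboxylation of the vinyllithium and spontaneous lactonisation of the Z-γ-hydroxy acid 15 on acidification build the butenolide without a palladium catalyst that could ionise the allylic lactone C–O bond.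

Step 8
Reactants: 16 (5R)-3-{[(tert-butyldimethylsilyl)oxy]methyl}-5-vinylfuran-2(5H)-one
Product: 17 (5R)-3-(bromomethyl)-5-vinylfuran-2(5H)-one
Conditions: Ph3PBr2 (1.2 equiv), CH2Cl2, 0 °C to rt
Reagents that add atoms: dibromotriphenylphosphorane, BrP(Br)(c1ccccc1)(c1ccccc1)c1ccccc1
Why: Ph3PBr2 converts the primary allylic silyl ether directly into the bromide (silyloxyphosphonium formation then SN2 displacement by bromide), which avoids a radical bromination that would attack the doubly activated C5–H.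

Step 9
Reactants: 7 (3Z,6S)-3,7-dimethyl-6-(triethylsilyloxy)octa-3,7-dienal; 17 (5R)-3-(bromomethyl)-5-vinylfuran-2(5H)-one
Product: 19 (4R,5R)-4-[(1S,3Z,6S)-1-hydroxy-3,7-dimethyl-6-(triethylsilyloxy)octa-3,7-dien-1-yl]-3-methylidene-5-vinyloxolan-2-one, via allylzinc bromide 18 (not isolated)
Conditions: Zn dust (3 equiv), THF–saturated aq NH4Cl 2:1, 0 °C to rt, 17 added slowly
Reagents that add atoms: none
Why: Barbier allylation in which the allylzinc 18 reacts at its γ-carbon (SE2′) through a chair Zimmerman–Traxler transition state on the face anti to the vinyl group, creating the exo-methylene lactone with C7 trans to C6 (7R) and, because the ring makes the allyl unit E-configured, the anti carbinol 8S that step 13 inverts.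

Step 10
Reactants: 20 angelic acid
Product: 21 (2Z)-2-methylbut-2-en-1-ol
Conditions: LiAlH4, Et2O, 0 °C
Reagents that add atoms: none
Why: LiAlH4 reduces the carboxylic acid to the primary allylic alcohol in a 1,2-sense without isomerising the Z olefin.

Step 11
Reactants: 21 (2Z)-2-methylbut-2-en-1-ol
Product: 22 [(2S,3R)-2,3-dimethyloxiran-2-yl]methanol
Conditions: Ti(OiPr)4 (10 mol%), L-(+)-diethyl tartrate (12 mol%), t-BuOOH, 4 Å molecular sieves, CH2Cl2, −20 °C
Reagents that add atoms: tert-butyl hydroperoxide, CC(C)(C)OO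
Why: Sharpless asymmetric epoxidation with the L-(+)-tartrate titanium catalyst delivers oxygen to the face of the Z-allylic alcohol that gives the 2S,3R epoxy alcohol, the olefin geometry fixing the two methyl groups trans.

Step 12
Reactants: 22 [(2S,3R)-2,3-dimethyloxiran-2-yl]methanol
Product: 23 (2R,3R)-2,3-dimethyloxirane-2-carboxylic acid
Conditions: RuCl3 (2 mol%), NaIO4 (3 equiv), EtOAc–MeCN–H2O, rt
Reagents that add atoms: sodium periodate, [Na+].[O-]I(=O)(=O)=O
Why: RuO4-catalysed oxidation (Sharpless RuCl3/NaIO4 conditions) takes the primary alcohol to the acid without touching the epoxide, the change from 2S to 2R being only a change in CIP priorities.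

Step 13
Reactants: 19 (4R,5R)-4-[(1S,3Z,6S)-1-hydroxy-3,7-dimethyl-6-(triethylsilyloxy)octa-3,7-dien-1-yl]-3-methylidene-5-vinyloxolan-2-one; 23 (2R,3R)-2,3-dimethyloxirane-2-carboxylic acid
Product: 24 (1R,3Z,6S)-3,7-dimethyl-1-[(2R,3R)-4-methylidene-5-oxo-2-vinyloxolan-3-yl]-6-(triethylsilyloxy)octa-3,7-dien-1-yl (2R,3R)-2,3-dimethyloxirane-2-carboxylate
Conditions: PPh3 and DIAD (1.5 equiv each, betaine pre-formed), toluene, 0 °C; then 23 and 19, 0 °C to rt
Reagents that add atoms: none
Why: Mitsunobu esterification in which the C8 alkoxyphosphonium ion is displaced by the epoxy carboxylate in an SN2 step with clean inversion, turning 8S into the required 8R ester (the carbinol is homoallylic on both sides, so no SN2′ path exists).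

Step 14
Reactants: 24 (the ester from step 13)
Product: 25 (1R)-2-{(2S,3R)-2-methyl-3-[(2S)-3-methyl-2-(triethylsilyloxy)but-3-en-1-yl]oxiran-2-yl}-1-[(2R,3R)-4-methylidene-5-oxo-2-vinyloxolan-3-yl]ethyl (2R,3R)-2,3-dimethyloxirane-2-carboxylate
Conditions: D-fructose-derived Shi ketone (30 mol%), KHSO5 (as Oxone), K2CO3, n-Bu4NHSO4, MeCN–CH2(OMe)2–aq Na2B4O7 buffer, 0 °C
Reagents that add atoms: potassium peroxymonosulfate, [K+].[O-]S(=O)(=O)OO
Why: Shi asymmetric epoxidation in which the D-fructose-derived dioxirane attacks the only electron-rich trisubstituted olefin through the spiro transition state from the face that gives the 1R,10S epoxide (the same facial sense as for 1-phenylcyclohexene), the cis relationship coming from the arene-derived Z olefin, whereas the 1,1-disubstituted, monosubstituted and acrylate olefins react far more slowly.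

Step 15
Reactants: 25 (the epoxide from step 14)
Product: 26 1β,10β-epoxy-3β-(triethylsilyloxy)-8β-[(2R,3R)-2,3-dimethyloxirane-2-carbonyloxy]germacra-4Z,11(13)-dien-12,6α-olide
Conditions: second-generation Hoveyda–Grubbs catalyst RuCl2(H2IMes)(=CH–C6H4-2-OiPr) (20 mol% in two portions), 1,4-benzoquinone (10 mol%), toluene (0.5 mM), 80 °C, argon sparge
Reagents that add atoms: none
Why: Ring-closing metathesis between the C6 vinyl group and the 1,1-disubstituted C4 olefin releases ethene and closes the ten-membered ring, the strain of an E-cyclodecene and the turn imposed by the cis-epoxide enforcing the 4Z geometry.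

Step 16
Reactants: 26 (the silyl ether from step 15)
Product: 27 CNP0268255.3
Conditions: HF·pyridine, pyridine, THF, 0 °C
Reagents that add atoms: none
Why: Buffered fluoride desilylation removes the triethylsilyl ether to free the C3 hydroxyl under conditions that leave both epoxides, the ester and the α-methylene lactone intact.

## Compound list

1 | 3-methylanisole | COc1cccc(C)c1 | starting material
2 | 1-methoxy-5-methylcyclohexa-1,4-diene | COC1=CCC=C(C)C1 | intermediate
3 | methyl (3Z)-6-hydroperoxy-6-methoxy-3-methylhex-3-enoate | COC(=O)C/C(C)=C\CC(OC)OO | intermediate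
4 | methyl (3Z)-3-methyl-6-oxohex-3-enoate | COC(=O)C/C(C)=C\CC=O | intermediate
5 | 2-iodopropene | C=C(C)I | starting material
6 | methyl (3Z,6S)-3,7-dimethyl-6-(triethylsilyloxy)octa-3,7-dienoate | C=C(C)[C@@H](O[Si](CC)(CC)CC)C/C=C(/C)CC(=O)OC | intermediate
7 | (3Z,6S)-3,7-dimethyl-6-(triethylsilyloxy)octa-3,7-dienal | C=C(C)[C@@H](O[Si](CC)(CC)CC)C/C=C(/C)CC=O | intermediate
8 | acrolein | C=CC=O | starting material
9 | tert-butyldimethyl(prop-2-yn-1-yloxy)silane | C#CCO[Si](C)(C)C(C)(C)C | starting material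
10 | methyl{3-[(tert-butyldimethylsilyl)oxy]prop-1-yn-1-yl}zinc | C[Zn]C#CCO[Si](C)(C)C(C)(C)C | intermediate
11 | (3R)-6-[(tert-butyldimethylsilyl)oxy]hex-1-en-4-yn-3-ol | C=C[C@@H](O)C#CCO[Si](C)(C)C(C)(C)C | intermediate
12 | sodium (5R)-3-{[(tert-butyldimethylsilyl)oxy]methyl}-2,2-bis(2-methoxyethoxy)-5-vinyl-2,5-dihydro-1,2-oxaluminol-2-uide | [Na+].C=C[C@H]1O[Al-](OCCOC)(OCCOC)C(CO[Si](C)(C)C(C)(C)C)=C1 | intermediate
13 | (3R,4Z)-6-[(tert-butyldimethylsilyl)oxy]-5-iodohexa-1,4-dien-3-ol | C=C[C@@H](O)/C=C(\I)CO[Si](C)(C)C(C)(C)C | intermediate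
14 | lithium (3R)-6-[(tert-butyldimethylsilyl)oxy]-5-lithiohexa-1,4-dien-3-olate (lithium in the place of iodine, geometry retained) | C=C[C@@H](O[Li])/C=C(\[Li])CO[Si](C)(C)C(C)(C)C | intermediate
15 | (2Z,4R)-2-{[(tert-butyldimethylsilyl)oxy]methyl}-4-hydroxyhexa-2,5-dienoic acid | C=C[C@@H](O)/C=C(\C(=O)O)CO[Si](C)(C)C(C)(C)C | intermediate
16 | (5R)-3-{[(tert-butyldimethylsilyl)oxy]methyl}-5-vinylfuran-2(5H)-one | O=C1O[C@H](C=C)C=C1CO[Si](C)(C)C(C)(C)C | intermediate
17 | (5R)-3-(bromomethyl)-5-vinylfuran-2(5H)-one | O=C1O[C@H](C=C)C=C1CBr | intermediate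
18 | bromo{[(5R)-2-oxo-5-vinyl-2,5-dihydrofuran-3-yl]methyl}zinc | O=C1O[C@H](C=C)C=C1C[Zn]Br | intermediate
19 | (4R,5R)-4-[(1S,3Z,6S)-1-hydroxy-3,7-dimethyl-6-(triethylsilyloxy)octa-3,7-dien-1-yl]-3-methylidene-5-vinyloxolan-2-one | C=C1C(=O)O[C@H](C=C)[C@H]1[C@@H](O)C/C(C)=C\C[C@H](O[Si](CC)(CC)CC)C(C)=C | intermediate
20 | angelic acid, (2Z)-2-methylbut-2-enoic acid | C/C=C(/C)C(=O)O | starting material
21 | (2Z)-2-methylbut-2-en-1-ol | C/C=C(/C)CO | intermediate
22 | [(2S,3R)-2,3-dimethyloxiran-2-yl]methanol | OC[C@]1(C)O[C@@H]1C | intermediate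
23 | (2R,3R)-2,3-dimethyloxirane-2-carboxylic acid | OC(=O)[C@]1(C)O[C@@H]1C | intermediate
24 | (1R,3Z,6S)-3,7-dimethyl-1-[(2R,3R)-4-methylidene-5-oxo-2-vinyloxolan-3-yl]-6-(triethylsilyloxy)octa-3,7-dien-1-yl (2R,3R)-2,3-dimethyloxirane-2-carboxylate | C=C1C(=O)O[C@H](C=C)[C@H]1[C@H](OC(=O)[C@]2(C)O[C@@H]2C)C/C(C)=C\C[C@H](O[Si](CC)(CC)CC)C(C)=C | intermediate
25 | (1R)-2-{(2S,3R)-2-methyl-3-[(2S)-3-methyl-2-(triethylsilyloxy)but-3-en-1-yl]oxiran-2-yl}-1-[(2R,3R)-4-methylidene-5-oxo-2-vinyloxolan-3-yl]ethyl (2R,3R)-2,3-dimethyloxirane-2-carboxylate | C=C1C(=O)O[C@H](C=C)[C@H]1[C@H](OC(=O)[C@]2(C)O[C@@H]2C)C[C@]3(C)O[C@@H]3C[C@H](O[Si](CC)(CC)CC)C(C)=C | intermediate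
26 | 1β,10β-epoxy-3β-(triethylsilyloxy)-8β-[(2R,3R)-2,3-dimethyloxirane-2-carbonyloxy]germacra-4Z,11(13)-dien-12,6α-olide | C=C1C(=O)O[C@@H]2/C=C(/C)[C@@H](O[Si](CC)(CC)CC)C[C@H]3O[C@@]3(C)C[C@@H](OC(=O)[C@]3(C)O[C@@H]3C)[C@@H]12 | intermediate
27 | CNP0268255.3, 1β,10β-epoxy-3β-hydroxy-8β-[(2R,3R)-2,3-dimethyloxirane-2-carbonyloxy]germacra-4Z,11(13)-dien-12,6α-olide | C=C1C(=O)O[C@@H]2/C=C(/C)[C@@H](O)C[C@H]3O[C@@]3(C)C[C@@H](OC(=O)[C@]3(C)O[C@@H]3C)[C@@H]12 | target

## Step count and risks

Total: 16 steps. Longest linear sequence: 9 steps (1–4, 9, 13–16 from 3-methylanisole; the butenolide branch 5–8, 9, 13–16 is equally long).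

The three steps most likely to fail:

**Step 15 (ring-closing metathesis to a strained ten-membered ring with a trisubstituted olefin).** The fallback sets out from 19 and comes back at 26; it forges the ring on a leaner substrate and installs the ester and epoxide on the macrocycle. Ring-closing metathesis of 19 (same ruthenium catalyst, toluene, 80 °C, high dilution), with neither the epoxide nor the bulky ester present, gives the macrocyclic dienol 8α-hydroxy-3β-(triethylsilyloxy)germacra-1(10)Z,4Z,11(13)-trien-12,6α-olide F7. Mitsunobu esterification of F7 with 23 (inversion at C8) gives 8β-[(2R,3R)-2,3-dimethyloxirane-2-carbonyloxy]-3β-(triethylsilyloxy)germacra-1(10)Z,4Z,11(13)-trien-12,6α-olide F8. Shi epoxidation of F8 is chemoselective for C1=C10, because the ring C4=C5 olefin is deactivated by two allylic C–O bonds, and gives 26.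

**Step 13 (Mitsunobu inversion at a β-branched carbinol with a hindered acid).** The fallback sets out from 17 (with 7) and comes back at 24; it makes the 8R carbinol directly so that no inversion is needed. Bu3SnLi (THF, −78 °C) converts 17 into the allylstannane (5R)-3-[(tributylstannyl)methyl]-5-vinylfuran-2(5H)-one F1. BF3·OEt2-promoted addition of F1 to 7 (CH2Cl2, −78 °C) runs through an open transition state and gives the syn carbinol (4R,5R)-4-[(1R,3Z,6S)-1-hydroxy-3,7-dimethyl-6-(triethylsilyloxy)octa-3,7-dien-1-yl]-3-methylidene-5-vinyloxolan-2-one F2, the C8 epimer of 19. Yamaguchi esterification of F2 with 23 (2,4,6-trichlorobenzoyl chloride, Et3N, DMAP, toluene) goes with retention and gives 24.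

**Step 14 (Shi epoxidation: enantioselectivity on a Z-trisubstituted olefin and selectivity among four olefins).** The fallback sets out from 6 and comes back at 25; it sets the epoxide by a hydroxyl-directed, ligand-controlled epoxidation before fragment union. LiAlH4 (Et2O, 0 °C) reduces 6 to the homoallylic alcohol (3Z,6S)-3,7-dimethyl-6-(triethylsilyloxy)octa-3,7-dien-1-ol F3. Epoxidation with VO(OiPr)3, a chiral bishydroxamic acid ligand and cumene hydroperoxide (Yamamoto conditions for Z-homoallylic alcohols) gives 2-{(2S,3R)-2-methyl-3-[(2S)-3-methyl-2-(triethylsilyloxy)but-3-en-1-yl]oxiran-2-yl}ethan-1-ol F4. Dess–Martin oxidation (NaHCO3, CH2Cl2, 0 °C) gives 2-{(2S,3R)-2-methyl-3-[(2S)-3-methyl-2-(triethylsilyloxy)but-3-en-1-yl]oxiran-2-yl}acetaldehyde F5, used at once. Zinc Barbier coupling of F5 with 17 as in step 9 gives (4R,5R)-4-[(1S)-1-hydroxy-2-{(2S,3R)-2-methyl-3-[(2S)-3-methyl-2-(triethylsilyloxy)but-3-en-1-yl]oxiran-2-yl}ethyl]-3-methylidene-5-vinyloxolan-2-one F6. Mitsunobu esterification of F6 with 23 as in step 13 gives 25.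

## Further compounds

F1 | step 13 | (5R)-3-[(tributylstannyl)methyl]-5-vinylfuran-2(5H)-one | O=C1O[C@H](C=C)C=C1C[Sn](CCCC)(CCCC)CCCC
F2 | step 13 | (4R,5R)-4-[(1R,3Z,6S)-1-hydroxy-3,7-dimethyl-6-(triethylsilyloxy)octa-3,7-dien-1-yl]-3-methylidene-5-vinyloxolan-2-one | C=C1C(=O)O[C@H](C=C)[C@H]1[C@H](O)C/C(C)=C\C[C@H](O[Si](CC)(CC)CC)C(C)=C
F3 | step 14 | (3Z,6S)-3,7-dimethyl-6-(triethylsilyloxy)octa-3,7-dien-1-ol | C=C(C)[C@@H](O[Si](CC)(CC)CC)C/C=C(/C)CCO
F4 | step 14 | 2-{(2S,3R)-2-methyl-3-[(2S)-3-methyl-2-(triethylsilyloxy)but-3-en-1-yl]oxiran-2-yl}ethan-1-ol | C=C(C)[C@@H](O[Si](CC)(CC)CC)C[C@H]1O[C@@]1(C)CCO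
F5 | step 14 | 2-{(2S,3R)-2-methyl-3-[(2S)-3-methyl-2-(triethylsilyloxy)but-3-en-1-yl]oxiran-2-yl}acetaldehyde | C=C(C)[C@@H](O[Si](CC)(CC)CC)C[C@H]1O[C@@]1(C)CC=O
F6 | step 14 | (4R,5R)-4-[(1S)-1-hydroxy-2-{(2S,3R)-2-methyl-3-[(2S)-3-methyl-2-(triethylsilyloxy)but-3-en-1-yl]oxiran-2-yl}ethyl]-3-methylidene-5-vinyloxolan-2-one | C=C1C(=O)O[C@H](C=C)[C@H]1[C@@H](O)C[C@]2(C)O[C@@H]2C[C@H](O[Si](CC)(CC)CC)C(C)=C
F7 | step 15 | 8α-hydroxy-3β-(triethylsilyloxy)germacra-1(10)Z,4Z,11(13)-trien-12,6α-olide | C=C1C(=O)O[C@@H]2/C=C(/C)[C@@H](O[Si](CC)(CC)CC)C/C=C(/C)C[C@H](O)[C@@H]12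
F8 | step 15 | 8β-[(2R,3R)-2,3-dimethyloxirane-2-carbonyloxy]-3β-(triethylsilyloxy)germacra-1(10)Z,4Z,11(13)-trien-12,6α-olide | C=C1C(=O)O[C@@H]2/C=C(/C)[C@@H](O[Si](CC)(CC)CC)C/C=C(/C)C[C@@H](OC(=O)[C@]3(C)O[C@@H]3C)[C@@H]12
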